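Everything rests on making ring A by enlargement. A cis-hydrindane is built by asymmetric Robinson annulation and cuprate addition so that C5 carries a 2-hydroxyprop-2-yl group (the future C4) beside the quaternary C10. Ionisation at C4 triggers a Wagner–Meerwein shift of C3 from C5 to C4: the cyclopentane C1–C2–C3–C5–C10 becomes cyclohexane ring A with its gem-dimethyl carbon in place, and the C5 cation collapses to the C5=C6 olefin. The step exploits the C4(Me2)–C5(H)–C6(O) array at the junction of rings A and B: hydroboration then sets C5–H and C6–O anti to the C10 methyl. The catalysis-set C5 centre relays chirality to C10 before it is erased.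

Key step: step 5

Remark: labdane numbering is used throughout (ring carbons C1–C10, side-chain carbons C11/C12, ester carbon C17); C9 is an unassigned epimer mixture from 7 to 18 (no descriptor in those SMILES) and is fixed thermodynamically in step 8; compounds 5, 16 and 23 are taken as purchasable.

Step 1
Reactants: 1 methyl 2-oxocyclopentane-1-carboxylate; 2 methyl vinyl ketone
Product: 4 methyl (7aR)-5-oxo-2,3,5,6,7,7a-hexahydro-1H-indene-7a-carboxylate, via Michael adduct 3 (not isolated)
Conditions: 6'-hydroxy cinchona catalyst of the 9-O-(9-phenanthryl)cupreidine/cupreine pair (10 mol %), toluene, −20 °C; then TsOH·H2O, reflux, Dean–Stark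
Reagents that add atoms: none
Why: Asymmetric Michael addition under bifunctional base/hydrogen-bond catalysis sets the quaternary C5 centre (the pseudoenantiomer of the catalyst that delivers the R adduct is the one used), and acid-mediated intramolecular aldol condensation (Robinson annulation) closes ring B onto the ring ketone, the only six-membered mode open to the methyl ketone.

Step 2
Reactants: 4 methyl (7aR)-5-oxo-2,3,5,6,7,7a-hexahydro-1H-indene-7a-carboxylate; 5 2-chloroethyl trifluoromethanesulfonate
Product: 7 methyl (3aR,7aR)-4-(2-chloroethyl)-3a-methyl-5-oxooctahydro-1H-indene-7a-carboxylate (cis-fused; C9 epimers), via lithium enolate 6 (not isolated)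
Conditions: Me2CuLi, Et2O, −40 → 0 °C; then 5, THF, −40 → 0 °C
Reagents that add atoms: lithium dimethylcuprate [Li+].C[Cu-]C
Why: Tandem conjugate addition–enolate alkylation: the Gilman cuprate should add to C10 on the face that gives the cis-fused hydrindane (methyl cis to the angular ester), relaying the C5 configuration to the quaternary C10, and the regiodefined C8=C9 lithium enolate is C-alkylated by the primary triflate in THF without a dipolar cosolvent to disfavour O-alkylation.

Step 3
Reactants: 7 methyl (3aR,7aR)-4-(2-chloroethyl)-3a-methyl-5-oxooctahydro-1H-indene-7a-carboxylate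
Product: 8 methyl (3aR,7aR)-4-(2-chloroethyl)-5,5-(ethylenedioxy)-3a-methyloctahydro-1H-indene-7a-carboxylate
Conditions: ethylene glycol, TsOH·H2O (cat.), benzene, reflux, Dean–Stark
Reagents that add atoms: ethylene glycol OCCO
Why: Acid-catalysed ketalisation masks the C8 ketone as a dioxolane for the organolithium and borane steps, while the hindered angular ester and the primary chloride are inert.

Step 4
Reactants: 8 methyl (3aR,7aR)-4-(2-chloroethyl)-5,5-(ethylenedioxy)-3a-methyloctahydro-1H-indene-7a-carboxylate
Product: 10 2-[(3aR,7aR)-4-(2-chloroethyl)-5,5-(ethylenedioxy)-3a-methyloctahydro-1H-inden-7a-yl]propan-2-ol, via methyl ketone 9 (not isolated)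
Conditions: MeLi (5 equiv), Et2O, 0 °C → rt; then H2O
Reagents that add atoms: methyllithium [Li]C
Why: Double addition of methyllithium to the ester through the methyl ketone gives the tertiary carbinol that holds the future C4 with both of its methyl groups; the small nucleophile should reach the hindered carbonyl, and the ketal and primary chloride do not react at this temperature.

Step 5
Reactants: 10 2-[(3aR,7aR)-4-(2-chloroethyl)-5,5-(ethylenedioxy)-3a-methyloctahydro-1H-inden-7a-yl]propan-2-ol
Product: 13 9-(2-chloroethyl)-8,8-(ethylenedioxy)-4,4,10β-trimethyl-Δ5(6)-octalin, via tertiary cation 11 (not isolated), via ring-expanded cation 12 (not isolated)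
Conditions: TsOH (anhydrous, 0.2 equiv), ethylene glycol (2 equiv), benzene, 80 °C, Dean–Stark
Reagents that add atoms: none
Why: Protonation and loss of water from the neopentylic carbinol give the tertiary C4 cation 11, which is flanked only by the quaternary C5, so no hydride shift can intervene and a 1,2-alkyl shift follows. Migration of C3 from C5 to C4 enlarges the cyclopentane to cyclohexane ring A, a Wagner–Meerwein (Demjanov-type) ring expansion whose closest precedent is the acid-mediated cyclopentylcarbinyl-to-cyclohexyl rearrangement of terpenoid carbinols; no ring is closed by cyclisation, ring A arises purely by this one-carbon enlargement with C3–C4 as the only new ring bond. The selectivity needed is C3 over C6 or C10 migration: the C3 shift relieves five-ring strain and gives the unstrained tertiary cation 12, whereas a C6 shift would build a seven-membered ring B and a C10 shift a bridgehead cation. Cation 12 can lose a proton only from C6, because C4 and C10 are quaternary, so the trisubstituted C5=C6 olefin is the single elimination product. No stereocentre is created: C10 is untouched and keeps its configuration, the C5 centre that relayed it is deliberately erased, and ethylene glycol with water removal keeps the C8 dioxolane intact.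

Step 6
Reactants: 13 9-(2-chloroethyl)-8,8-(ethylenedioxy)-4,4,10β-trimethyl-Δ5(6)-octalin
Product: 15 9-(2-chloroethyl)-8,8-(ethylenedioxy)-4,4,10β-trimethyl-5α-H-trans-decalin-6α-ol, via alkylborane 14 (not isolated)
Conditions: BH3·THF, THF, 0 → 40 °C; then NaOH, H2O2, 0 °C → rt
Reagents that add atoms: hydrogen peroxide OO
Why: Hydroboration–oxidation: borane should add syn from the α face, anti to the axial C10 and C4β methyl groups, with boron on the less substituted C6, so that C5–H and C6–O are both set α (trans-decalin) and the C–B bond is oxidised with retention.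

Step 7
Reactants: 15 9-(2-chloroethyl)-8,8-(ethylenedioxy)-4,4,10β-trimethyl-5α-H-trans-decalin-6α-ol; 16 (R)-2-methylbutanoic acid
Product: 18 9-(2-chloroethyl)-8,8-(ethylenedioxy)-4,4,10β-trimethyl-5α-H-trans-decalin-6α-yl (R)-2-methylbutanoate, via mixed anhydride 17 (not isolated)
Conditions: 16, 2,4,6-trichlorobenzoyl chloride, Et3N, THF, rt; then 15, DMAP, toluene, 60 °C
Reagents that add atoms: none
Why: Yamaguchi esterification transfers the acyl group from the mixed anhydride to the hindered equatorial alcohol through the acylpyridinium, a pathway that should leave the α-stereocentre of the acid untouched; acylating at the ketal stage avoids a base-sensitive β-acyloxy ketone.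

Step 8
Reactants: 18 9-(2-chloroethyl)-8,8-(ethylenedioxy)-4,4,10β-trimethyl-5α-H-trans-decalin-6α-yl (R)-2-methylbutanoate
Product: 19 9β-(2-chloroethyl)-4,4,10β-trimethyl-8-oxo-5α,9α-H-trans-decalin-6α-yl (R)-2-methylbutanoate
Conditions: 2 M HCl, THF, 40 °C
Reagents that add atoms: water O
Why: Acid hydrolysis of the dioxolane frees the C8 ketone, and acid-catalysed enolisation toward C9 in the rigid trans-decalin should equilibrate both epimers to the equatorial 9β side chain (thermodynamic control), while the equatorial 6α-acyloxy group is poorly aligned for β-elimination.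

Step 9
Reactants: 19 9β-(2-chloroethyl)-4,4,10β-trimethyl-8-oxo-5α,9α-H-trans-decalin-6α-yl (R)-2-methylbutanoate
Product: 21 9β-(2-chloroethyl)-4,4,10β-trimethyl-8-(trifluoromethanesulfonyloxy)-5α,9α-H-octal-7-en-6α-yl (R)-2-methylbutanoate, via lithium enolate 20 (not isolated)
Conditions: LiN(SiMe3)2, THF, −78 °C; then PhNTf2, −78 → −20 °C; then aq NH4Cl
Reagents that add atoms: N-phenylbis(trifluoromethanesulfonimide) O=S(=O)(N(c1ccccc1)S(=O)(=O)C(F)(F)F)C(F)(F)F
Why: Kinetic enolisation and O-triflation: the amide base should remove the axial C7 proton in preference to the hindered tertiary C9 proton and is too weak to deprotonate the branched ester, and at −78 °C the equatorial C6–O bond lies near the nodal plane of the enolate so loss of the acyloxy group should be slow.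

Step 10
Reactants: 21 9β-(2-chloroethyl)-4,4,10β-trimethyl-8-(trifluoromethanesulfonyloxy)-5α,9α-H-octal-7-en-6α-yl (R)-2-methylbutanoate
Product: 22 methyl 9β-(2-chloroethyl)-6α-[(R)-2-methylbutanoyloxy]-4,4,10β-trimethyl-5α,9α-H-octal-7-ene-8-carboxylate
Conditions: Pd(OAc)2, dppf, CO (1 atm), MeOH, Et3N, DMF, 60 °C
Reagents that add atoms: carbon monoxide [C-]#[O+]; methanol CO
Why: Palladium-catalysed methoxycarbonylation of the enol triflate installs the C17 ester on C8 with the C7=C8 olefin in place; the alkyl chloride is inert, and the allylic ester resists ionisation because zerovalent palladium would have to approach from the methyl-shielded β face.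

Step 11
Reactants: 22 methyl 9β-(2-chloroethyl)-6α-[(R)-2-methylbutanoyloxy]-4,4,10β-trimethyl-5α,9α-H-octal-7-ene-8-carboxylate; 23 3-bromofuran-2(5H)-one
Product: 25 methyl 6α-[(R)-2-methylbutanoyloxy]labda-7,13-dien-16,15-olid-17-oate (CNP0147155.1), via primary iodide 24 (not isolated)
Conditions: NiBr2(dme), 4,4'-di-tert-butyl-2,2'-bipyridine, Zn dust, NaI (1.5 equiv), N,N-dimethylacetamide, 60 °C
Reagents that add atoms: none
Why: Nickel-catalysed reductive cross-electrophile coupling joins C12 to C13 after in situ Finkelstein exchange, the vinyl bromide entering by oxidative addition and the primary alkyl partner as a radical; esters, the enoate and the butenolide are tolerated under these neutral conditions.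

Compound list
1 | methyl 2-oxocyclopentane-1-carboxylate | COC(=O)C1CCCC1=O | starting material
2 | methyl vinyl ketone (but-3-en-2-one) | CC(=O)C=C | starting material
3 | methyl (1R)-2-oxo-1-(3-oxobutyl)cyclopentane-1-carboxylate | COC(=O)[C@@]1(CCC(C)=O)CCCC1=O | intermediate
4 | methyl (7aR)-5-oxo-2,3,5,6,7,7a-hexahydro-1H-indene-7a-carboxylate | COC(=O)[C@@]12CCCC1=CC(=O)CC2 | intermediate
5 | 2-chloroethyl trifluoromethanesulfonate | ClCCOS(=O)(=O)C(F)(F)F | starting material
6 | lithium C8=C9 enolate of methyl (3aR,7aR)-3a-methyl-5-oxooctahydro-1H-indene-7a-carboxylate (cis-fused) | COC(=O)[C@@]12CCC[C@]1(C)C=C([O-])CC2.[Li+] | intermediate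
7 | methyl (3aR,7aR)-4-(2-chloroethyl)-3a-methyl-5-oxooctahydro-1H-indene-7a-carboxylate (cis-fused; C9 epimers) | COC(=O)[C@@]12CCC[C@]1(C)C(CCCl)C(=O)CC2 | intermediate
8 | methyl (3aR,7aR)-4-(2-chloroethyl)-5,5-(ethylenedioxy)-3a-methyloctahydro-1H-indene-7a-carboxylate | COC(=O)[C@@]12CCC[C@]1(C)C(CCCl)C1(OCCO1)CC2 | intermediate
9 | 1-[(3aR,7aR)-4-(2-chloroethyl)-5,5-(ethylenedioxy)-3a-methyloctahydro-1H-inden-7a-yl]ethan-1-one | CC(=O)[C@@]12CCC[C@]1(C)C(CCCl)C1(OCCO1)CC2 | intermediate
10 | 2-[(3aR,7aR)-4-(2-chloroethyl)-5,5-(ethylenedioxy)-3a-methyloctahydro-1H-inden-7a-yl]propan-2-ol | CC(C)(O)[C@@]12CCC[C@]1(C)C(CCCl)C1(OCCO1)CC2 | intermediate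
11 | tertiary 2-propyl (C4) cation on C5 of the hydrindane ketal | C[C+](C)[C@@]12CCC[C@]1(C)C(CCCl)C1(OCCO1)CC2 | intermediate
12 | ring-expanded tertiary C5 cation of the 4,4,10β-trimethyldecalin ketal | C[C@]12CCCC(C)(C)[C+]1CCC1(OCCO1)C2CCCl | intermediate
13 | 9-(2-chloroethyl)-8,8-(ethylenedioxy)-4,4,10β-trimethyl-Δ5(6)-octalin (C9 epimers) | C[C@]12CCCC(C)(C)C1=CCC1(OCCO1)C2CCCl | intermediate
14 | 6α-boryl-9-(2-chloroethyl)-8,8-(ethylenedioxy)-4,4,10β-trimethyl-5α-H-trans-decalin | B[C@H]1CC3(OCCO3)C(CCCl)[C@@]2(C)CCCC(C)(C)[C@H]12 | intermediate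
15 | 9-(2-chloroethyl)-8,8-(ethylenedioxy)-4,4,10β-trimethyl-5α-H-trans-decalin-6α-ol | O[C@H]1CC3(OCCO3)C(CCCl)[C@@]2(C)CCCC(C)(C)[C@H]12 | intermediate
16 | (R)-2-methylbutanoic acid | CC[C@@H](C)C(=O)O | starting material
17 | (R)-2-methylbutanoic 2,4,6-trichlorobenzoic anhydride | CC[C@@H](C)C(=O)OC(=O)c1c(Cl)cc(Cl)cc1Cl | intermediate
18 | 9-(2-chloroethyl)-8,8-(ethylenedioxy)-4,4,10β-trimethyl-5α-H-trans-decalin-6α-yl (R)-2-methylbutanoate | CC[C@@H](C)C(=O)O[C@H]1CC3(OCCO3)C(CCCl)[C@@]2(C)CCCC(C)(C)[C@H]12 | intermediate
19 | 9β-(2-chloroethyl)-4,4,10β-trimethyl-8-oxo-5α,9α-H-trans-decalin-6α-yl (R)-2-methylbutanoate | CC[C@@H](C)C(=O)O[C@H]1CC(=O)[C@H](CCCl)[C@@]2(C)CCCC(C)(C)[C@H]12 | intermediate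
20 | lithium C7=C8 enolate of 19 | CC[C@@H](C)C(=O)O[C@H]1C=C([O-])[C@H](CCCl)[C@@]2(C)CCCC(C)(C)[C@H]12.[Li+] | intermediate
21 | 9β-(2-chloroethyl)-4,4,10β-trimethyl-8-(trifluoromethanesulfonyloxy)-5α,9α-H-octal-7-en-6α-yl (R)-2-methylbutanoate | CC[C@@H](C)C(=O)O[C@H]1C=C(OS(=O)(=O)C(F)(F)F)[C@H](CCCl)[C@@]2(C)CCCC(C)(C)[C@H]12 | intermediate
22 | methyl 9β-(2-chloroethyl)-6α-[(R)-2-methylbutanoyloxy]-4,4,10β-trimethyl-5α,9α-H-octal-7-ene-8-carboxylate | CC[C@@H](C)C(=O)O[C@H]1C=C(C(=O)OC)[C@H](CCCl)[C@@]2(C)CCCC(C)(C)[C@H]12 | intermediate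
23 | 3-bromofuran-2(5H)-one | O=C1OCC=C1Br | starting material
24 | methyl 9β-(2-iodoethyl)-6α-[(R)-2-methylbutanoyloxy]-4,4,10β-trimethyl-5α,9α-H-octal-7-ene-8-carboxylate | CC[C@@H](C)C(=O)O[C@H]1C=C(C(=O)OC)[C@H](CCI)[C@@]2(C)CCCC(C)(C)[C@H]12 | intermediate
25 | methyl 6α-[(R)-2-methylbutanoyloxy]labda-7,13-dien-16,15-olid-17-oate (CNP0147155.1) | CC[C@@H](C)C(=O)O[C@H]1C=C(C(=O)OC)[C@H](CCC2=CCOC2=O)[C@@]2(C)CCCC(C)(C)[C@H]12 | target

Total step count: 11. Longest linear sequence: 11 steps (1 → 25); 2, 5, 16 and 23 are purchased and enter directly.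

Steps most likely to fail

Step 5: the cationic rearrangement may run in the wrong direction or too far, by migration of C6 in place of C3 or by reprotonation of the new olefin under the equilibrating acid followed by methyl shifts from C4 or C10. The fallback separates rearrangement from olefin formation. It sets out from 10, which is ionised with SOCl2 in CH2Cl2 at −20 °C without base so that the ion pair rearranges and collapses to the ring-expanded tertiary C5 chloride F1. Dehydrochlorination of F1 with DBU in toluene at 80 °C, an E2 process for which only the C6 hydrogens are available, comes back to the route at 13 without exposing the olefin to protic acid.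

Step 2: C-alkylation of the hindered enolate beside the new quaternary C10 may be slow, O-alkylation by the hard triflate or loss of triflate to residual cuprate may compete, and proton exchange may let the γ-chloro ketone close to a cyclopropane. The fallback sets out from 4 and traps the cuprate enolate with allyl bromide in THF/HMPA to give the C9-allyl ketone F2. Ketalisation (ethylene glycol, TsOH, benzene) gives the allyl dioxolane F3, and ozonolysis (O3, CH2Cl2, −78 °C, then PPh3) gives the dioxolane aldehyde F4. Reduction with NaBH4 in MeOH gives the 2-hydroxyethyl dioxolane F5, and Appel chlorination (PPh3, CCl4) comes back to the route at 8.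

Step 11: the reductive coupling may be diverted by hydrodehalogenation or homocoupling of either partner and by conjugate radical addition to the butenolide. The fallback replaces it with a preformed organometallic. It sets out from 22, where Finkelstein exchange (NaI, acetone, reflux) gives the primary iodide 24 as an isolated compound. Zinc insertion (Zn dust, LiCl, THF, 40 °C) gives the alkylzinc iodide F6, and Negishi coupling of F6 with 23 (Pd(PPh3)4, THF, 50 °C) comes back to the route at 25.

Further compounds
F1 | step 5 | 5-chloro-9-(2-chloroethyl)-8,8-(ethylenedioxy)-4,4,10β-trimethyldecalin (C5 and C9 unassigned) | C[C@]12CCCC(C)(C)C1(Cl)CCC1(OCCO1)C2CCCl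
F2 | step 2 | methyl (3aR,7aR)-4-allyl-3a-methyl-5-oxooctahydro-1H-indene-7a-carboxylate (C9 epimers) | COC(=O)[C@@]12CCC[C@]1(C)C(CC=C)C(=O)CC2
F3 | step 2 | methyl (3aR,7aR)-4-allyl-5,5-(ethylenedioxy)-3a-methyloctahydro-1H-indene-7a-carboxylate | COC(=O)[C@@]12CCC[C@]1(C)C(CC=C)C1(OCCO1)CC2
F4 | step 2 | methyl (3aR,7aR)-5,5-(ethylenedioxy)-3a-methyl-4-(2-oxoethyl)octahydro-1H-indene-7a-carboxylate | COC(=O)[C@@]12CCC[C@]1(C)C(CC=O)C1(OCCO1)CC2
F5 | step 2 | methyl (3aR,7aR)-5,5-(ethylenedioxy)-4-(2-hydroxyethyl)-3a-methyloctahydro-1H-indene-7a-carboxylate | COC(=O)[C@@]12CCC[C@]1(C)C(CCO)C1(OCCO1)CC2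
F6 | step 11 | alkylzinc iodide of 24 (zinc on C12) | CC[C@@H](C)C(=O)O[C@H]1C=C(C(=O)OC)[C@H](CC[Zn]I)[C@@]2(C)CCCC(C)(C)[C@H]12
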